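**Plan**

1. Ring numbering used throughout: C1 = quaternary carbon (methyl, vinyl), C2 = CH2, C3 = CH–O(acyl), C4 = CH(acrylic acid), C5 = CH–OH, C6 = CH(hydroxypropenyl). Retrosynthesis: cut the C3–O ester, then the C–CO2H bond of the acrylic acid (enol triflate + CO), return vinyl to nitrile and remove C1–CH3, then cut ring bonds C2–C3 and C5–C6 in one stroke, last the Morita–Baylis–Hillman C–C bond.
2. Enabling feature: C3–C4–C5 is a masked dihydroxyacetone (C4 a former ketone carbon; O3 and O5 cis-1,3 and bridgeable as an acetonide) whose two α-carbons are nucleophilic as an enamine. C2–C1–C6 is the allyl unit of a 2-(bromomethyl)alk-2-enenitrile (C2 = CH2Br, C6 = β-carbon, nitrile on C1 = latent vinyl), a 1,3-bis-electrophile.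
3. Forward: dienyl bromide (4 steps) + 2,2-dimethyl-1,3-dioxan-5-one → one-pot α,α′-annulation closes the only ring as a 2,4-dioxabicyclo[3.3.1]nonan-9-one. Then ketone → acetyl, C1 methylation, nitrile → vinyl, acetonide release, enol triflate, esterification, carbonylation, desilylation.
4. Stereochemistry: C3 (absolute) from the C2-symmetric (2S,5S)-2,5-dimethylpyrrolidine enamine; C5 cis to C3 through the acetonide bridge; C6 from the alkene geometry through the chair Michael closure; C1 by exo-face methylation of the bridged nitrile anion; C4 by equilibration to the equatorial acetyl.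

Key step: step 5

Remark: the facial sense of the enamine alkylation in step 5 is assigned from the steric model of the C2-symmetric amine (attack anti to the methyl group flanking the enamine double bond); were the opposite sense found, the (2R,5R)-amine would take its place.

Step 1
Reactants: 1 2-methylidenepropane-1,3-diol
Product: 2 2-{[tert-butyl(diphenyl)silyl]oxymethyl}prop-2-en-1-ol
Conditions: NaH (1.0 equiv), THF, 0 °C; TBDPSCl (1.0 equiv), 0 → 23 °C
Reagents that add atoms: tert-butyl(chloro)diphenylsilane, CC(C)(C)[Si](Cl)(c1ccccc1)c1ccccc1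
Why: One equivalent of NaH gives the poorly soluble monoalkoxide of the symmetric diol, which is silylated once (Williamson-type O-silylation); no stereocentre.

Step 2
Reactants: 2 2-{[tert-butyl(diphenyl)silyl]oxymethyl}prop-2-en-1-ol
Product: 3 2-{[tert-butyl(diphenyl)silyl]oxymethyl}prop-2-enal
Conditions: activated MnO2 (10 equiv), CH2Cl2, 23 °C
Reagents that add atoms: none
Why: Activated MnO2 should oxidise the allylic alcohol to the enal without touching the silyl ether (allylic alcohol oxidation).

Step 3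
Reactants: 3 2-{[tert-butyl(diphenyl)silyl]oxymethyl}prop-2-enal; 4 prop-2-enenitrile
Product: 5 rac-4-{[tert-butyl(diphenyl)silyl]oxymethyl}-3-hydroxy-2-methylidenepent-4-enenitrile
Conditions: DABCO (0.3 equiv), excess prop-2-enenitrile as solvent, 23 °C
Reagents that add atoms: none
Why: Morita–Baylis–Hillman reaction: the DABCO–acrylonitrile zwitterion adds to the aldehyde carbonyl in a pure addition that keeps every atom of both partners; the carbinol stereocentre is racemic and is erased in step 4.

Step 4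
Reactants: 5 rac-4-{[tert-butyl(diphenyl)silyl]oxymethyl}-3-hydroxy-2-methylidenepent-4-enenitrile
Product: 6 (2E)-2-(bromomethyl)-4-{[tert-butyl(diphenyl)silyl]oxymethyl}penta-2,4-dienenitrile (alkenyl group cis to the nitrile)
Conditions: PBr3 (0.4 equiv), Et2O, −10 → 0 °C
Reagents that add atoms: phosphorus tribromide, BrP(Br)Br
Why: PBr3 should convert the Morita–Baylis–Hillman alcohol into the rearranged primary allylic bromide (SN2′ transposition under thermodynamic control), the alkenyl group ending cis to the small linear nitrile.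

Step 5
Reactants: 7 2,2-dimethyl-1,3-dioxan-5-one; 6 (2E)-2-(bromomethyl)-4-{[tert-butyl(diphenyl)silyl]oxymethyl}penta-2,4-dienenitrile
Product: 11 (1R,5S,6R)-6-(3-{[tert-butyl(diphenyl)silyl]oxy}prop-1-en-2-yl)-3,3-dimethyl-9-oxo-2,4-dioxabicyclo[3.3.1]nonane-7-carbonitrile (C7 epimers), via dioxinyl enamine 8 (not isolated), via C-alkylated enamine 9 (not isolated), via bicyclic iminium bromide 10 (not isolated)
Conditions: (2S,5S)-2,5-dimethylpyrrolidine (1.1 equiv), 4 Å molecular sieves, benzene, 23 °C; then 6, i-Pr2NEt, MeCN, 0 → 60 °C; then aq. AcOH/NaOAc, 23 °C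
Reagents that add atoms: water, O
Why: Enamine 8 attacks the unhindered primary allylic bromide of 6 at C2 (SN2), the resulting iminium tautomerises to the less substituted α′-enamine 9, whose enamine carbon (C5) adds to C6, the β-carbon of the alkylidene nitrile, and hydrolysis of iminium 10 returns the ketone, so that C2–C3 and C5–C6 form in one flask. The closest known reaction type is the enamine α,α′-annulation of cyclic ketones with 2-(bromomethyl)acrylic acid derivatives (Stork enamine alkylation followed by intramolecular Michael addition) giving bicyclo[3.3.1]nonan-9-ones. The first bond is intermolecular; the cyclohexane then closes by a 6-endo-trig Michael addition through a chair. C3 is set by the C2-symmetric pyrrolidine, whose methyl group on the carbon flanking the enamine double bond shields one face; C5 is forced cis to C3 because the three-carbon tether can only bridge the dioxane diaxially. C6 follows from the alkene geometry: the alkenyl group, trans to C2 across the double bond, becomes equatorial on the new chair and hence cis to O5; C1 stays epimeric until step 7. The step needs C- over N-alkylation, attack at CH2Br rather than SN2′ attack, and 1,4- rather than 1,6-addition to the dienyl nitrile; these should be secured by reversible N-alkylation, the unhindered primary bromide, and the preference for a six- over an eight-membered ring.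

Step 6
Reactants: 11 bicyclic keto nitrile (as above)
Product: 12 (1R,5S,6R)-6-(3-{[tert-butyl(diphenyl)silyl]oxy}prop-1-en-2-yl)-9-(1-methoxyethylidene)-3,3-dimethyl-2,4-dioxabicyclo[3.3.1]nonane-7-carbonitrile (C7 epimers; E/Z mixture)
Conditions: (1-methoxyethyl)triphenylphosphonium chloride, KOt-Bu, THF, 0 → 45 °C
Reagents that add atoms: (1-methoxyethyl)triphenylphosphonium chloride, COC(C)[P+](c1ccccc1)(c1ccccc1)c1ccccc1.[Cl-]
Why: Wittig olefination with the α-methoxyethylidene ylide should turn the non-enolisable, electron-poor C9 ketone into an enol ether (masked acetyl group, inert to LDA and i-Bu2AlH, and no longer able to leave as an enolate in a retro-Michael opening); the E/Z mixture is inconsequential.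

Step 7
Reactants: 12 enol ether nitrile (as above)
Product: 13 (1R,5S,6R,7S)-6-(3-{[tert-butyl(diphenyl)silyl]oxy}prop-1-en-2-yl)-9-(1-methoxyethylidene)-3,3,7-trimethyl-2,4-dioxabicyclo[3.3.1]nonane-7-carbonitrile (methyl exo; nitrile endo)
Conditions: LDA (1.3 equiv), THF, −78 °C; MeI, −78 → −20 °C
Reagents that add atoms: iodomethane, CI
Why: α-Alkylation of the nitrile-stabilised carbanion: MeI should approach the exo face of C7, away from the dioxane bridge, so that methyl becomes exo and the nitrile endo (cis to both ring oxygens), which sets the quaternary centre.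

Step 8
Reactants: 13 quaternary nitrile (as above)
Product: 14 (1R,5S,6S,7S)-6-(3-{[tert-butyl(diphenyl)silyl]oxy}prop-1-en-2-yl)-9-(1-methoxyethylidene)-3,3,7-trimethyl-2,4-dioxabicyclo[3.3.1]nonane-7-carbaldehyde
Conditions: i-Bu2AlH (1.5 equiv), toluene, −78 → −40 °C; then aq. NaOAc/AcOH (pH 5), 0 °C
Reagents that add atoms: water, O
Why: i-Bu2AlH should add once to the hindered tertiary nitrile, and buffered hydrolysis of the aldimine gives the aldehyde (nitrile half-reduction); the pH 5 work-up spares the enol ether.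

Step 9
Reactants: 14 aldehyde (as above)
Product: 15 (1R,5S,6R,7R)-6-(3-{[tert-butyl(diphenyl)silyl]oxy}prop-1-en-2-yl)-7-ethenyl-9-(1-methoxyethylidene)-3,3,7-trimethyl-2,4-dioxabicyclo[3.3.1]nonane
Conditions: Ph3PCH3Br, KN(SiMe3)2, THF, 0 → 23 °C
Reagents that add atoms: methyltriphenylphosphonium bromide, C[P+](c1ccccc1)(c1ccccc1)c1ccccc1.[Br-]
Why: Wittig methylenation of the neopentyl aldehyde installs the vinyl group; there is no epimerisable position next to the carbonyl.

Step 10
Reactants: 15 vinyl enol ether acetonide (as above)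
Product: 16 1-[(1R,2S,3R,4R,6R)-3-(3-{[tert-butyl(diphenyl)silyl]oxy}prop-1-en-2-yl)-4-ethenyl-2,6-dihydroxy-4-methylcyclohexyl]ethan-1-one (acetyl, both hydroxyls, the ethenyl group and the propenyl group all on one ring face)
Conditions: 1 M aq. HCl, THF, 23 °C
Reagents that add atoms: water, O
Why: Aqueous acid should hydrolyse the enol ether to the methyl ketone and the acetonide to the cis-1,3-diol; reversible acid-catalysed enolisation equilibrates C4 to the chair with acetyl, methyl and the alkenyl group equatorial and the two hydroxyls axial, the acetyl thus cis to both hydroxyls.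

Step 11
Reactants: 16 dihydroxy methyl ketone (as above)
Product: 17 the C3 triethylsilyl ether of 16 (C5 hydroxyl free)
Conditions: Et3SiCl (1.05 equiv), imidazole, DMF, −30 °C
Reagents that add atoms: chlorotriethylsilane, CC[Si](Cl)(CC)CC
Why: Silylation at low temperature should take the less hindered hydroxyl at C3 (flanked by the C2 methylene) in preference to the C5 hydroxyl next to the alkenyl-bearing C6 (steric differentiation).

Step 12
Reactants: 17 C3 triethylsilyl ether (as above)
Product: 18 the C3 triethylsilyl and C5 tert-butyldimethylsilyl bis-ether of 16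
Conditions: t-BuMe2SiOTf, 2,6-lutidine, CH2Cl2, −78 → −20 °C
Reagents that add atoms: tert-butyldimethylsilyl trifluoromethanesulfonate, CC(C)(C)[Si](C)(C)OS(=O)(=O)C(F)(F)F
Why: The powerful silyl triflate caps the remaining hindered axial hydroxyl as the robust TBS ether (O-silylation).

Step 13
Reactants: 18 bis-silyl methyl ketone (as above)
Product: 19 the enol triflate of 18: C4 carries a 1-(trifluoromethanesulfonyloxy)ethenyl group (ring stereocentres unchanged)
Conditions: KN(SiMe3)2 (1.1 equiv), THF, −78 °C; PhNTf2, −78 → 0 °C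
Reagents that add atoms: N-phenylbis(trifluoromethanesulfonimide), O=S(=O)(N(c1ccccc1)S(=O)(=O)C(F)(F)F)C(F)(F)F
Why: Kinetic deprotonation of the methyl ketone at the unhindered methyl group and O-triflation should give the terminal enol triflate without touching the C4 methine (enol triflate formation).

Step 14
Reactants: 19 enol triflate (as above)
Product: 20 the C3 alcohol: 19 without the triethylsilyl group
Conditions: PPTS (0.1 equiv), MeOH/CH2Cl2, 0 °C
Reagents that add atoms: none
Why: PPTS in methanol should cleave the secondary triethylsilyl ether selectively in the presence of the TBS and TBDPS ethers (graded silyl ether lability).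

Step 15
Reactants: 21 3-methylfuran-2(5H)-one
Product: 23 (2Z)-4-(acetyloxy)-2-methylbut-2-enoic acid, via sodium hydroxy-enoate 22 (not isolated)
Conditions: NaOH (1.0 equiv), H2O/THF, 0 → 23 °C; evaporate; Ac2O, pyridine, 0 °C; 1 M HCl to pH 3
Reagents that add atoms: sodium hydroxide, [Na+].[OH-]; acetic anhydride, CC(=O)OC(C)=O
Why: Saponification of the butenolide fixes the Z geometry (carboxylate and CH2OH cis, as in the ring), and acetylation of the salt before acidification prevents relactonisation.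

Step 16
Reactants: 20 C3 alcohol (as above); 23 (2Z)-4-(acetyloxy)-2-methylbut-2-enoic acid
Product: 25 the C3 (2Z)-4-(acetyloxy)-2-methylbut-2-enoate of 20, via mixed anhydride 24 (not isolated)
Conditions: 2,4,6-trichlorobenzoyl chloride, Et3N, THF, 0 °C; then 20, DMAP (0.2 equiv), toluene, 23 °C
Reagents that add atoms: none
Why: Yamaguchi esterification: the C3 hydroxyl should attack mixed anhydride 24 at the less hindered butenoyl carbonyl under DMAP catalysis, with retention at C3.

Step 17
Reactants: 25 ester enol triflate (as above)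
Product: 26 2-substituted prop-2-enoic acid: the target carrying a TBS ether at C5 and a TBDPS ether on the primary allylic alcohol
Conditions: Pd(OAc)2 (5 mol %), PPh3 (10 mol %), CO (1 atm), KOAc, DMF/H2O (20:1), 23 °C; aq. NaH2PO4
Reagents that add atoms: carbon monoxide, [C-]#[O+]; water, O
Why: Oxidative addition of zerovalent palladium into the vinyl triflate, CO insertion and capture of the acyl-palladium by acetate/water should give the 2-substituted acrylic acid (hydroxycarbonylation of an enol triflate); lactonisation is excluded because O3 is acylated and O5 silylated.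

Step 18
Reactants: 26 bis-silyl acid (as above)
Product: 27 2-[(1S,2R,4R,5R,6S)-2-{[(2Z)-4-(acetyloxy)-2-methylbut-2-enoyl]oxy}-4-ethenyl-6-hydroxy-5-(3-hydroxyprop-1-en-2-yl)-4-methylcyclohexyl]prop-2-enoic acid (target)
Conditions: HF·pyridine, pyridine, THF, 0 → 23 °C
Reagents that add atoms: none
Why: Buffered HF·pyridine should remove the TBS and TBDPS ethers without cleaving the acetate or the enoate ester and without strong acid that could lactonise the hydroxy acid (fluoride desilylation).

**Compound list**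

1 | 2-methylidenepropane-1,3-diol | C=C(CO)CO | starting material
2 | 2-{[tert-butyl(diphenyl)silyl]oxymethyl}prop-2-en-1-ol | C=C(CO)CO[Si](c1ccccc1)(c1ccccc1)C(C)(C)C | intermediate
3 | 2-{[tert-butyl(diphenyl)silyl]oxymethyl}prop-2-enal | C=C(C=O)CO[Si](c1ccccc1)(c1ccccc1)C(C)(C)C | intermediate
4 | prop-2-enenitrile | C=CC#N | starting material
5 | rac-4-{[tert-butyl(diphenyl)silyl]oxymethyl}-3-hydroxy-2-methylidenepent-4-enenitrile | C=C(C#N)C(O)C(=C)CO[Si](c1ccccc1)(c1ccccc1)C(C)(C)C | intermediate
6 | (2E)-2-(bromomethyl)-4-{[tert-butyl(diphenyl)silyl]oxymethyl}penta-2,4-dienenitrile | N#C/C(CBr)=C\C(=C)CO[Si](c1ccccc1)(c1ccccc1)C(C)(C)C | intermediate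
7 | 2,2-dimethyl-1,3-dioxan-5-one | CC1(C)OCC(=O)CO1 | starting material
8 | (2S,5S)-1-(2,2-dimethyl-4H-1,3-dioxin-5-yl)-2,5-dimethylpyrrolidine | CC1(C)OC=C(CO1)N1[C@@H](C)CC[C@@H]1C | intermediate
9 | (2S,5S)-1-{(4R)-4-[(2Z)-2-cyano-4-{[tert-butyl(diphenyl)silyl]oxymethyl}penta-2,4-dienyl]-2,2-dimethyl-4H-1,3-dioxin-5-yl}-2,5-dimethylpyrrolidine | N#C/C(C[C@H]1OC(C)(C)OC=C1N1[C@@H](C)CC[C@@H]1C)=C\C(=C)CO[Si](c1ccccc1)(c1ccccc1)C(C)(C)C | intermediate
10 | bicyclic (2S,5S)-2,5-dimethylpyrrolidinium-1-ylidene bromide of ketone 11 | N#CC1C[C@H]2OC(C)(C)O[C@@H]([C@H]1C(=C)CO[Si](c1ccccc1)(c1ccccc1)C(C)(C)C)C2=[N+]1[C@@H](C)CC[C@@H]1C.[Br-] | intermediate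
11 | (1R,5S,6R)-6-(3-{[tert-butyl(diphenyl)silyl]oxy}prop-1-en-2-yl)-3,3-dimethyl-9-oxo-2,4-dioxabicyclo[3.3.1]nonane-7-carbonitrile, C7 epimers | N#CC1C[C@H]2OC(C)(C)O[C@@H]([C@H]1C(=C)CO[Si](c1ccccc1)(c1ccccc1)C(C)(C)C)C2=O | intermediate
12 | 9-(1-methoxyethylidene) analogue of 11, C7 epimers, E/Z mixture | N#CC1C[C@H]2OC(C)(C)O[C@@H]([C@H]1C(=C)CO[Si](c1ccccc1)(c1ccccc1)C(C)(C)C)C2=C(C)OC | intermediate
13 | (1R,5S,6R,7S)-7-methyl-7-carbonitrile (methyl exo, nitrile endo) | N#C[C@@]1(C)C[C@H]2OC(C)(C)O[C@@H]([C@H]1C(=C)CO[Si](c1ccccc1)(c1ccccc1)C(C)(C)C)C2=C(C)OC | intermediate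
14 | (1R,5S,6S,7S)-7-methyl-7-carbaldehyde | O=C[C@@]1(C)C[C@H]2OC(C)(C)O[C@@H]([C@H]1C(=C)CO[Si](c1ccccc1)(c1ccccc1)C(C)(C)C)C2=C(C)OC | intermediate
15 | (1R,5S,6R,7R)-7-ethenyl-7-methyl enol ether acetonide | C=C[C@@]1(C)C[C@H]2OC(C)(C)O[C@@H]([C@H]1C(=C)CO[Si](c1ccccc1)(c1ccccc1)C(C)(C)C)C2=C(C)OC | intermediate
16 | 1-[(1R,2S,3R,4R,6R)-3-(3-{[tert-butyl(diphenyl)silyl]oxy}prop-1-en-2-yl)-4-ethenyl-2,6-dihydroxy-4-methylcyclohexyl]ethan-1-one | C=C[C@@]1(C)C[C@@H](O)[C@@H](C(C)=O)[C@@H](O)[C@H]1C(=C)CO[Si](c1ccccc1)(c1ccccc1)C(C)(C)C | intermediate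
17 | C3 triethylsilyl ether of 16 | C=C[C@@]1(C)C[C@@H](O[Si](CC)(CC)CC)[C@@H](C(C)=O)[C@@H](O)[C@H]1C(=C)CO[Si](c1ccccc1)(c1ccccc1)C(C)(C)C | intermediate
18 | C3 triethylsilyl, C5 tert-butyldimethylsilyl bis-ether of 16 | C=C[C@@]1(C)C[C@@H](O[Si](CC)(CC)CC)[C@@H](C(C)=O)[C@@H](O[Si](C)(C)C(C)(C)C)[C@H]1C(=C)CO[Si](c1ccccc1)(c1ccccc1)C(C)(C)C | intermediate
19 | enol triflate of 18 (1-(trifluoromethanesulfonyloxy)ethenyl at C4) | C=C[C@@]1(C)C[C@@H](O[Si](CC)(CC)CC)[C@@H](C(=C)OS(=O)(=O)C(F)(F)F)[C@@H](O[Si](C)(C)C(C)(C)C)[C@H]1C(=C)CO[Si](c1ccccc1)(c1ccccc1)C(C)(C)C | intermediate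
20 | C3 alcohol (19 without the triethylsilyl group) | C=C[C@@]1(C)C[C@@H](O)[C@@H](C(=C)OS(=O)(=O)C(F)(F)F)[C@@H](O[Si](C)(C)C(C)(C)C)[C@H]1C(=C)CO[Si](c1ccccc1)(c1ccccc1)C(C)(C)C | intermediate
21 | 3-methylfuran-2(5H)-one | CC1=CCOC1=O | starting material
22 | sodium (2Z)-4-hydroxy-2-methylbut-2-enoate | [Na+].[O-]C(=O)/C(C)=C\CO | intermediate
23 | (2Z)-4-(acetyloxy)-2-methylbut-2-enoic acid | OC(=O)/C(C)=C\COC(C)=O | intermediate
24 | (2Z)-4-(acetyloxy)-2-methylbut-2-enoic 2,4,6-trichlorobenzoic anhydride | O=C(OC(=O)/C(C)=C\COC(C)=O)c1c(Cl)cc(Cl)cc1Cl | intermediate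
25 | C3 (2Z)-4-(acetyloxy)-2-methylbut-2-enoate of 20 | C=C[C@@]1(C)C[C@@H](OC(=O)/C(C)=C\COC(C)=O)[C@@H](C(=C)OS(=O)(=O)C(F)(F)F)[C@@H](O[Si](C)(C)C(C)(C)C)[C@H]1C(=C)CO[Si](c1ccccc1)(c1ccccc1)C(C)(C)C | intermediate
26 | bis-silyl ether (C5 O-TBS, primary O-TBDPS) of 27 | C=C[C@@]1(C)C[C@@H](OC(=O)/C(C)=C\COC(C)=O)[C@@H](C(=C)C(=O)O)[C@@H](O[Si](C)(C)C(C)(C)C)[C@H]1C(=C)CO[Si](c1ccccc1)(c1ccccc1)C(C)(C)C | intermediate
27 | 2-[(1S,2R,4R,5R,6S)-2-{[(2Z)-4-(acetyloxy)-2-methylbut-2-enoyl]oxy}-4-ethenyl-6-hydroxy-5-(3-hydroxyprop-1-en-2-yl)-4-methylcyclohexyl]prop-2-enoic acid | C=C[C@@]1(C)C[C@@H](OC(=O)/C(C)=C\COC(C)=O)[C@@H](C(=C)C(=O)O)[C@@H](O)[C@H]1C(=C)CO | target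

**Step count**

Total steps: 18. Longest linear sequence: 17 steps (steps 1–14 and 16–18).

**Steps most likely to fail**

Step 5. Enantio- and diastereocontrol may erode in the first enamine alkylation, and N-alkylation, SN2′ attack or oligomerisation of the dienyl bromide may compete. The fallback runs from 7 back to 11. Ketone 7 is condensed with (R)-1-amino-2-(methoxymethyl)pyrrolidine to the RAMP hydrazone F1. Its lithium azaenolate (t-BuLi, THF, −78 °C) is alkylated with 6 at −100 °C to the monoalkylated hydrazone F2. A second deprotonation (LDA, −78 → 0 °C) closes F2 by the same intramolecular Michael addition to the bicyclic hydrazone F3. Two-phase saturated aqueous oxalic acid/Et2O then returns ketone 11 and the auxiliary.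

Step 6. The bulky, strongly basic α-methoxy ylide may fail to condense with the hindered, readily hydrated bridged ketone (slow addition, reversion of the betaine), and its basicity may trigger retro-Michael opening of the ring through the nitrile anion. The fallback runs from 11 back to 12. The smaller lithiated (1-methoxyethyl)diphenylphosphine oxide (LDA, THF, −78 °C) is added to 11 in an irreversible Horner–Wittig addition to give the β-hydroxy phosphine oxide F4. F4 is isolated and eliminated separately with NaH in THF at 50 °C to the same enol ether 12.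

Step 17. Zerovalent palladium may ionise the allylic acetate of the side chain (loss of acetate or scrambling of the Z-enoate) in competition with oxidative addition into the vinyl triflate. The fallback runs from 19 to 27 and moves the carbonylation ahead of the esterification. Triflate 19 is carbonylated in the presence of 2-(trimethylsilyl)ethanol (Pd(OAc)2, PPh3, CO, Et3N, DMF, 23 °C) to the 2-(trimethylsilyl)ethyl acrylate F5. The triethylsilyl ether is removed (PPTS, MeOH, 0 °C) to give the C3 alcohol F6, which is esterified with mixed anhydride 24 (DMAP, toluene) to the fully protected ester F7. Tris(dimethylamino)sulfonium difluorotrimethylsilicate buffered with AcOH in DMF then removes the 2-(trimethylsilyl)ethyl ester and both silyl ethers to give 27.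

Further compounds
F1 | step 5 | (R)-N-(2,2-dimethyl-1,3-dioxan-5-ylidene)-2-(methoxymethyl)pyrrolidin-1-amine | CC1(C)OCC(=NN2CCC[C@@H]2COC)CO1
F2 | step 5 | monoalkylated RAMP hydrazone (4R; (2Z)-2-cyano-4-(silyloxymethyl)penta-2,4-dienyl at C4 of the dioxane) | N#C/C(C[C@H]1OC(C)(C)OCC1=NN1CCC[C@@H]1COC)=C\C(=C)CO[Si](c1ccccc1)(c1ccccc1)C(C)(C)C
F3 | step 5 | RAMP hydrazone of ketone 11 | N#CC1C[C@H]2OC(C)(C)O[C@@H]([C@H]1C(=C)CO[Si](c1ccccc1)(c1ccccc1)C(C)(C)C)C2=NN1CCC[C@@H]1COC
F4 | step 6 | 9-hydroxy-9-[1-(diphenylphosphoryl)-1-methoxyethyl] adduct of ketone 11 (mixture at the new centres) | N#CC1C[C@H]2OC(C)(C)O[C@@H]([C@H]1C(=C)CO[Si](c1ccccc1)(c1ccccc1)C(C)(C)C)C2(O)C(C)(OC)P(=O)(c1ccccc1)c1ccccc1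
F5 | step 17 | 2-(trimethylsilyl)ethyl acrylate from 19 (C3 O-triethylsilyl, C5 O-TBS) | C=C[C@@]1(C)C[C@@H](O[Si](CC)(CC)CC)[C@@H](C(=C)C(=O)OCC[Si](C)(C)C)[C@@H](O[Si](C)(C)C(C)(C)C)[C@H]1C(=C)CO[Si](c1ccccc1)(c1ccccc1)C(C)(C)C
F6 | step 17 | C3 alcohol of F5 | C=C[C@@]1(C)C[C@@H](O)[C@@H](C(=C)C(=O)OCC[Si](C)(C)C)[C@@H](O[Si](C)(C)C(C)(C)C)[C@H]1C(=C)CO[Si](c1ccccc1)(c1ccccc1)C(C)(C)C
F7 | step 17 | C3 (2Z)-4-(acetyloxy)-2-methylbut-2-enoate of F6 | C=C[C@@]1(C)C[C@@H](OC(=O)/C(C)=C\COC(C)=O)[C@@H](C(=C)C(=O)OCC[Si](C)(C)C)[C@@H](O[Si](C)(C)C(C)(C)C)[C@H]1C(=C)CO[Si](c1ccccc1)(c1ccccc1)C(C)(C)C
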